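**Strategy**

Everything rests on cutting O1–C8a and C4a–C5, which unfolds rings A and B into one chain on the preformed quaternary C8. The key step refolds it in one operation: the C2 hydroxyl adds to C8a (ring B) and C4a then C-acylates an acylketene at C5 (ring A). It exploits ring A as a non-aromatic β-triketone that shares its C8a–O bond with the cis-2,3-dimethyl ring B (that oxygen is O1). The precursor is an open-chain acyl Meldrum's acid (C7 arm) in which the C2 hydroxyl is a silyl ether and the C8a/C4a/C4 diketone is held as its ynone (C8a≡C4a–C4=O), so that no enol lactonises onto the activated C7 acid and no water is released to quench the ketene.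

Key step: step 17

Remark on labels: O1, C2–C4, C4a, C5–C8 and C8a are the chromene positions of the target and are used for open-chain compounds as well.
Assumption: for the two catalyst-controlled steps (7 and 18) the antipode of the catalyst that gives the drawn configuration is fixed by a trial run on the real substrate, both antipodes being accessible.

**Route**

Step 1
Reactants: 1 (S)-4-benzyloxazolidin-2-one; 2 3-methylbut-2-enoyl chloride
Product: 3 (S)-4-benzyl-3-(3-methylbut-2-enoyl)oxazolidin-2-one
Conditions: n-BuLi, THF, −78 °C; then 2, −78 → 0 °C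
Reagents that add atoms: none
Why: N-acylation of the lithiated oxazolidinone by the acid chloride (nucleophilic acyl substitution) installs the senecioyl chain on the auxiliary without forming a stereocentre.

Step 2
Reactants: 3 N-senecioyl oxazolidinone; 4 3-methylbut-3-en-1-ol
Product: 6 (S)-4-benzyl-3-[(S)-5-methyl-2-(prop-1-en-2-yl)hex-5-enoyl]oxazolidin-2-one, via homoallyl triflate 5 (not isolated)
Conditions: 4, Tf2O, 2,6-lutidine, CH2Cl2–pentane, −78 °C, cold filtration; filtrate added to 3, NaN(SiMe3)2, THF, −78 → −50 °C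
Reagents that add atoms: none
Why: Deconjugative asymmetric enolate alkylation: γ-deprotonation gives the chelated (Z)-dienolate, which the highly reactive primary triflate alkylates at C-α at −78 °C on the face away from the benzyl group, so the new centre is (S) and the double bond ends as the isopropenyl group.

Step 3
Reactants: 6 alkylated imide
Product: 7 (S)-5-methyl-2-(prop-1-en-2-yl)hex-5-en-1-ol
Conditions: LiBH4, MeOH (1 equiv), Et2O, 0 °C
Reagents that add atoms: none
Why: Reductive cleavage of the N-acyl oxazolidinone with LiBH4 (hydride attack on the exocyclic carbonyl) frees the primary alcohol and the auxiliary under conditions too mild to epimerise the α-centre or move the β,γ-double bond.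

Step 4
Reactants: 7 (S)-alcohol
Product: 8 (S)-3-(iodomethyl)-2,6-dimethylhepta-1,6-diene
Conditions: PPh3, I2, imidazole, CH2Cl2, 0 °C
Reagents that add atoms: iodine, II
Why: Appel-type iodination: the alkoxyphosphonium salt is displaced by iodide at the primary carbon (SN2), so the neighbouring stereocentre is not involved.

Step 5
Reactants: 9 3-(tert-butoxy)-3-oxopropanoic acid; 10 2,2-diphenylethanol
Product: 11 tert-butyl 2,2-diphenylethyl malonate
Conditions: EDC·HCl, DMAP (0.1 equiv), CH2Cl2, 0 → 23 °C
Reagents that add atoms: none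
Why: Steglich esterification of the malonic half-acid gives the mixed diester whose bulky tert-butyl and flat diphenylethyl groups are what the catalyst of step 7 and the hydride of step 8 later tell apart.

Step 6
Reactants: 11 mixed malonate (in excess); 8 (S)-iodide
Product: 12 1-tert-butyl 3-(2,2-diphenylethyl) 2-[(R)-5-methyl-2-(prop-1-en-2-yl)hex-5-en-1-yl]malonate (both epimers at the malonate carbon)
Conditions: NaH, DMF, 0 °C; then 8, 23 → 45 °C
Reagents that add atoms: none
Why: Malonic ester alkylation: the soft stabilised enolate displaces the primary iodide by SN2 with little E2, leaving the side-chain centre untouched (its descriptor changes from S to R only through the priority change) and the malonate carbon as a labile epimer mixture.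

Step 7
Reactants: 12 monoalkyl malonate; 13 1-bromo-3-methylbut-2-ene
Product: 14 1-tert-butyl 3-(2,2-diphenylethyl) (R)-2-(3-methylbut-2-en-1-yl)-2-[(R)-5-methyl-2-(prop-1-en-2-yl)hex-5-en-1-yl]malonate
Conditions: 13, N-spiro bis(binaphthyl)ammonium bromide bearing 3,4,5-trifluorophenyl groups (5 mol%), 50% aq KOH, PhMe, −40 °C
Reagents that add atoms: none
Why: Enantioselective phase-transfer alkylation of an α-monoalkyl malonate: the enolate, ion-paired with the chiral ammonium cation that discriminates the tert-butyl from the diphenylethyl ester face, is prenylated by the reactive allylic bromide to set quaternary C8 as (R) under catalyst control.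

Step 8
Reactants: 14 quaternary malonate
Product: 15 tert-butyl (R)-2-(hydroxymethyl)-5-methyl-2-[(R)-5-methyl-2-(prop-1-en-2-yl)hex-5-en-1-yl]hex-4-enoate
Conditions: LiBH4, MeOH (2 equiv), THF, 0 → 40 °C
Reagents that add atoms: none
Why: Chemoselective hydride reduction: LiBH4 reduces the primary alkyl ester of the activated malonate but not the hindered tert-butyl ester, turning the two arms on C8 into CH2OH (future C8a) and CO2t-Bu (future C7).

Step 9
Reactants: 15 hydroxy ester
Product: 16 tert-butyl (R)-2-formyl-5-methyl-2-[(R)-5-methyl-2-(prop-1-en-2-yl)hex-5-en-1-yl]hex-4-enoate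
Conditions: Dess–Martin periodinane, CH2Cl2, 0 → 23 °C
Reagents that add atoms: none
Why: Dess–Martin oxidation converts the neopentyl-type primary alcohol into the non-enolisable aldehyde under base-free conditions that avoid retro-Claisen loss of the formyl group.

Step 10
Reactants: 16 aldehyde
Product: 17 tert-butyl (R)-2-ethynyl-5-methyl-2-[(R)-5-methyl-2-(prop-1-en-2-yl)hex-5-en-1-yl]hex-4-enoate
Conditions: Me3SiCHN2, n-BuLi, THF, −78 °C; then 16, −78 → 0 °C
Reagents that add atoms: (trimethylsilyl)diazomethane, C[Si](C)(C)C=[N+]=[N-]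
Why: Colvin rearrangement: addition of LiC(N2)SiMe3 to the aldehyde, Peterson-type loss of LiOSiMe3 and 1,2-hydrogen shift in the alkylidene carbene give the terminal alkyne at low temperature without alkoxide, which suits the deformylation-prone α-formyl ester.

Step 11
Reactants: 18 (S)-4-benzyl-3-propionyloxazolidin-2-one; 19 acetaldehyde
Product: 20 (S)-4-benzyl-3-[(2S,3R)-3-hydroxy-2-methylbutanoyl]oxazolidin-2-one
Conditions: Bu2BOTf, i-Pr2NEt, CH2Cl2, −78 → 0 °C; 19, −78 → 0 °C; H2O2, pH 7 buffer, MeOH
Reagents that add atoms: none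
Why: Evans syn aldol: the (Z)-boron enolate adds to acetaldehyde through a chair transition state on the enolate face opposite the benzyl group, setting (2S,3R), the future C3/C2 pair.

Step 12
Reactants: 20 syn-aldol imide
Product: 21 (2S,3R)-3-hydroxy-N-methoxy-N,2-dimethylbutanamide
Conditions: MeNH(OMe)·HCl, AlMe3, CH2Cl2, −20 → 0 °C
Reagents that add atoms: N,O-dimethylhydroxylamine hydrochloride, CNOC.Cl
Why: Transamidation with the aluminium amide of N,O-dimethylhydroxylamine, assisted by the free β-hydroxyl, gives the Weinreb amide and releases the auxiliary without epimerising C-α.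

Step 13
Reactants: 21 hydroxy Weinreb amide
Product: 22 (2S,3R)-N-methoxy-N,2-dimethyl-3-[(triethylsilyl)oxy]butanamide
Conditions: Et3SiCl, imidazole, DMF, 0 → 23 °C
Reagents that add atoms: chlorotriethylsilane, CC[Si](Cl)(CC)CC
Why: Silyl ether formation masks the secondary hydroxyl through the organometallic and acylation steps with a group that mild acid removes at the start of the cascade.

Step 14
Reactants: 17 alkynyl tert-butyl ester; 22 silylated Weinreb amide
Product: 23 tert-butyl (R)-5-methyl-2-{(4S,5R)-4-methyl-3-oxo-5-[(triethylsilyl)oxy]hex-1-yn-1-yl}-2-[(R)-5-methyl-2-(prop-1-en-2-yl)hex-5-en-1-yl]hex-4-enoate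
Conditions: 17, i-PrMgCl·LiCl, THF, 0 → 23 °C; then 22, 0 → 23 °C
Reagents that add atoms: none
Why: Weinreb ketone synthesis: the alkynylmagnesium chloride made by deprotonating 17 adds once to the amide through a stable magnesium chelate, joining C4 to C4a≡C8a as the ynone without touching the tert-butyl ester or the α-centre.

Step 15
Reactants: 23 ynone tert-butyl ester
Product: 25 (R)-5-methyl-2-{(4S,5R)-4-methyl-3-oxo-5-[(triethylsilyl)oxy]hex-1-yn-1-yl}-2-[(R)-5-methyl-2-(prop-1-en-2-yl)hex-5-en-1-yl]hex-4-enoic acid, via triethylsilyl ester 24 (not isolated)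
Conditions: Et3SiOTf, 2,6-lutidine, CH2Cl2, −20 → 0 °C; then MeOH–H2O, 0 °C
Reagents that add atoms: none
Why: Silyl triflate-mediated tert-butyl ester cleavage: O-silylation and loss of isobutene give the silyl ester, hydrolysed on work-up to the C7 acid, without protic acid, so the alkenes, the ynone and the TES ether (whose exchange with the reagent is degenerate) survive.

Step 16
Reactants: 25 ynone acid; 26 Meldrum's acid
Product: 28 5-[(R)-1-hydroxy-5-methyl-2-{(4S,5R)-4-methyl-3-oxo-5-[(triethylsilyl)oxy]hex-1-yn-1-yl}-2-[(R)-5-methyl-2-(prop-1-en-2-yl)hex-5-en-1-yl]hex-4-en-1-ylidene]-2,2-dimethyl-1,3-dioxane-4,6-dione, via acid chloride 27 (not isolated)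
Conditions: 1-chloro-N,N,2-trimethylprop-1-en-1-amine, CH2Cl2, 0 °C; then 26, pyridine, 0 → 23 °C; cold aq KHSO4 wash, used crude
Reagents that add atoms: none
Why: C-acylation of Meldrum's acid by the acid chloride formed under neutral conditions gives the enolised acyl Meldrum's acid, and it is clean here because the diketone is latent as the ynone (no enol to lactonise onto the activated C7 carbonyl) and the hydroxyl is silylated.

Step 17
Reactants: 28 open-chain silyloxy ynone acyl Meldrum's acid
Product: 32 (2R,3S,8R)-5-hydroxy-2,3-dimethyl-8-(3-methylbut-2-en-1-yl)-8-[(R)-5-methyl-2-(prop-1-en-2-yl)hex-5-en-1-yl]-2,3-dihydro-4H-chromene-4,7(8H)-dione, via free hydroxy ynone 29 (not isolated), via ring B dihydropyranone 30 (not isolated), via acylketene 31 (not isolated)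
Conditions: PPTS (0.2 equiv), MeOH–CH2Cl2, 23 °C; evaporate; CSA (0.1 equiv), 4 Å MS, PhMe (0.005 M), 45 °C then 105 °C
Reagents that add atoms: none
Why: Mild acid in methanol removes the triethylsilyl group, and the freed C2 hydroxyl of 29 adds to C8a of the acid-activated ynone in a 6-endo-dig closure (O1–C8a, ring B), giving the vinylogous ester 30 with the C2–O bond and both methyl-bearing centres untouched, so the syn relationship of the aldol unit is carried over as the cis 2,3-dimethyl arrangement. At 105 °C the acyl Meldrum's acid fragments by retro-[4+2] loss of acetone and CO2 to the acylketene 31 (O=C5=C6H–C7=O), and the enol-ether carbon C4a attacks the ketene carbon C5 in a six-membered closure that leaves the C5=O outside the ring and the C5=C6 bond inside it (C4a–C5, ring A); loss of the C4a proton re-forms the C4a=C8a double bond and enolisation gives 32. The closest known reactions are the acid-mediated cyclisation of β-hydroxy ynones to 2,3-dihydropyran-4-ones and the thermolysis of acyl Meldrum's acids or dioxinones with intramolecular C-acylation. No stereocentre is formed, and ring A cannot aromatise because C8 carries two carbon substituents. The selectivity needed is C- over O-acylation and ring B before ketene: the C8a oxygen is already O1, the C4 oxygen could reach C5 only through an eight-membered ring, the two temperature stages separate the events, and since the ynone releases no water and methanol is evaporated nothing else traps the ketene. High dilution disfavours ketene dimerisation and the weak acid leaves C3 unepimerised.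

Step 18
Reactants: 32 bicyclic core; 33 (E)-hex-2-enal
Product: 34 tricyclic enol lactone in which a (4S)-4-propyl-3,4-dihydro-2H-pyran-2-one is fused to ring A through O–C5=C6 (chain C6–CH(Pr)–CH2–C(=O)–O–C5; other centres as in 32)
Conditions: 33 (1.5 equiv), aminoindanol-derived N-mesityl triazolium chloride (10 mol%), 3,3',5,5'-tetra-tert-butyldiphenoquinone (1.2 equiv), i-Pr2NEt, PhMe, 23 °C
Reagents that add atoms: none
Why: Oxidative NHC catalysis: the Breslow intermediate of the enal is oxidised to the (E)-hex-2-enoyl azolium, the nucleophilic enol carbon C6 adds to its β-carbon on the Si face dictated by the catalyst (new centre S), and acylation of the C5 enol oxygen closes the lactone and releases the carbene.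

Step 19
Reactants: 34 enol lactone
Product: 35 (S)-3-[(2R,3S,8R)-5-hydroxy-2,3-dimethyl-8-(3-methylbut-2-en-1-yl)-8-[(R)-5-methyl-2-(prop-1-en-2-yl)hex-5-en-1-yl]-4,7-dioxo-3,4,7,8-tetrahydro-2H-chromen-6-yl]hexanoic acid (CNP0294320.1)
Conditions: LiOH, THF–H2O, 0 °C; then cold 1 M HCl to pH 3
Reagents that add atoms: water, O
Why: Hydrolysis of the activated enol lactone by acyl–oxygen cleavage at 0 °C returns the C5 enol and the carboxylic acid, the substrate being held as the delocalised triketone enolate so that C3 is not epimerised and ring B stays closed.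

**Compound list**

1 | (S)-4-benzyloxazolidin-2-one | O=C1N[C@@H](Cc2ccccc2)CO1 | starting material
2 | 3-methylbut-2-enoyl chloride | CC(C)=CC(=O)Cl | starting material
3 | (S)-4-benzyl-3-(3-methylbut-2-enoyl)oxazolidin-2-one | CC(C)=CC(=O)N1[C@@H](Cc2ccccc2)COC1=O | intermediate
4 | 3-methylbut-3-en-1-ol | C=C(C)CCO | starting material
5 | 3-methylbut-3-en-1-yl trifluoromethanesulfonate | C=C(C)CCOS(=O)(=O)C(F)(F)F | intermediate (not isolated)
6 | (S)-4-benzyl-3-[(S)-5-methyl-2-(prop-1-en-2-yl)hex-5-enoyl]oxazolidin-2-one | C=C(C)CC[C@H](C(=O)N1[C@@H](Cc2ccccc2)COC1=O)C(=C)C | intermediate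
7 | (S)-5-methyl-2-(prop-1-en-2-yl)hex-5-en-1-ol | C=C(C)CC[C@H](CO)C(=C)C | intermediate
8 | (S)-3-(iodomethyl)-2,6-dimethylhepta-1,6-diene | C=C(C)CC[C@H](CI)C(=C)C | intermediate
9 | 3-(tert-butoxy)-3-oxopropanoic acid (mono-tert-butyl malonate) | CC(C)(C)OC(=O)CC(=O)O | starting material
10 | 2,2-diphenylethanol | OCC(c1ccccc1)c1ccccc1 | starting material
11 | tert-butyl 2,2-diphenylethyl malonate | CC(C)(C)OC(=O)CC(=O)OCC(c1ccccc1)c1ccccc1 | intermediate
12 | 1-tert-butyl 3-(2,2-diphenylethyl) 2-[(R)-5-methyl-2-(prop-1-en-2-yl)hex-5-en-1-yl]malonate, both epimers at the malonate carbon | C=C(C)CC[C@H](CC(C(=O)OC(C)(C)C)C(=O)OCC(c1ccccc1)c1ccccc1)C(=C)C | intermediate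
13 | 1-bromo-3-methylbut-2-ene (prenyl bromide) | CC(C)=CCBr | starting material
14 | 1-tert-butyl 3-(2,2-diphenylethyl) (R)-2-(3-methylbut-2-en-1-yl)-2-[(R)-5-methyl-2-(prop-1-en-2-yl)hex-5-en-1-yl]malonate | C=C(C)CC[C@H](C[C@@](CC=C(C)C)(C(=O)OC(C)(C)C)C(=O)OCC(c1ccccc1)c1ccccc1)C(=C)C | intermediate
15 | tert-butyl (R)-2-(hydroxymethyl)-5-methyl-2-[(R)-5-methyl-2-(prop-1-en-2-yl)hex-5-en-1-yl]hex-4-enoate | C=C(C)CC[C@H](C[C@@](CC=C(C)C)(C(=O)OC(C)(C)C)CO)C(=C)C | intermediate
16 | tert-butyl (R)-2-formyl-5-methyl-2-[(R)-5-methyl-2-(prop-1-en-2-yl)hex-5-en-1-yl]hex-4-enoate | C=C(C)CC[C@H](C[C@@](CC=C(C)C)(C(=O)OC(C)(C)C)C=O)C(=C)C | intermediate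
17 | tert-butyl (R)-2-ethynyl-5-methyl-2-[(R)-5-methyl-2-(prop-1-en-2-yl)hex-5-en-1-yl]hex-4-enoate | C=C(C)CC[C@H](C[C@@](CC=C(C)C)(C(=O)OC(C)(C)C)C#C)C(=C)C | intermediate
18 | (S)-4-benzyl-3-propionyloxazolidin-2-one | CCC(=O)N1[C@@H](Cc2ccccc2)COC1=O | starting material
19 | acetaldehyde | CC=O | starting material
20 | (S)-4-benzyl-3-[(2S,3R)-3-hydroxy-2-methylbutanoyl]oxazolidin-2-one | O=C([C@@H](C)[C@@H](C)O)N1[C@@H](Cc2ccccc2)COC1=O | intermediate
21 | (2S,3R)-3-hydroxy-N-methoxy-N,2-dimethylbutanamide | CON(C)C(=O)[C@@H](C)[C@@H](C)O | intermediate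
22 | (2S,3R)-N-methoxy-N,2-dimethyl-3-[(triethylsilyl)oxy]butanamide | CON(C)C(=O)[C@@H](C)[C@@H](C)O[Si](CC)(CC)CC | intermediate
23 | tert-butyl (R)-5-methyl-2-{(4S,5R)-4-methyl-3-oxo-5-[(triethylsilyl)oxy]hex-1-yn-1-yl}-2-[(R)-5-methyl-2-(prop-1-en-2-yl)hex-5-en-1-yl]hex-4-enoate | C=C(C)CC[C@H](C[C@@](CC=C(C)C)(C(=O)OC(C)(C)C)C#CC(=O)[C@@H](C)[C@@H](C)O[Si](CC)(CC)CC)C(=C)C | intermediate
24 | triethylsilyl ester of acid 25 (configuration as in 23) | C=C(C)CC[C@H](C[C@@](CC=C(C)C)(C(=O)O[Si](CC)(CC)CC)C#CC(=O)[C@@H](C)[C@@H](C)O[Si](CC)(CC)CC)C(=C)C | intermediate (not isolated)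
25 | (R)-5-methyl-2-{(4S,5R)-4-methyl-3-oxo-5-[(triethylsilyl)oxy]hex-1-yn-1-yl}-2-[(R)-5-methyl-2-(prop-1-en-2-yl)hex-5-en-1-yl]hex-4-enoic acid | C=C(C)CC[C@H](C[C@@](CC=C(C)C)(C(=O)O)C#CC(=O)[C@@H](C)[C@@H](C)O[Si](CC)(CC)CC)C(=C)C | intermediate
26 | Meldrum's acid (2,2-dimethyl-1,3-dioxane-4,6-dione) | CC1(C)OC(=O)CC(=O)O1 | starting material
27 | acid chloride of 25 (configuration as in 25) | C=C(C)CC[C@H](C[C@@](CC=C(C)C)(C(=O)Cl)C#CC(=O)[C@@H](C)[C@@H](C)O[Si](CC)(CC)CC)C(=C)C | intermediate (not isolated)
28 | 5-[(R)-1-hydroxy-5-methyl-2-{(4S,5R)-4-methyl-3-oxo-5-[(triethylsilyl)oxy]hex-1-yn-1-yl}-2-[(R)-5-methyl-2-(prop-1-en-2-yl)hex-5-en-1-yl]hex-4-en-1-ylidene]-2,2-dimethyl-1,3-dioxane-4,6-dione (key-step precursor) | C=C(C)CC[C@H](C[C@@](CC=C(C)C)(C(O)=C1C(=O)OC(C)(C)OC1=O)C#CC(=O)[C@@H](C)[C@@H](C)O[Si](CC)(CC)CC)C(=C)C | intermediate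
29 | desilylated 28: open-chain C2-hydroxy ynone acyl Meldrum's acid (configuration as in 28) | C=C(C)CC[C@H](C[C@@](CC=C(C)C)(C(O)=C1C(=O)OC(C)(C)OC1=O)C#CC(=O)[C@@H](C)[C@@H](C)O)C(=C)C | intermediate (not isolated)
30 | ring B closed: acyl Meldrum's acid whose C8 carries the (2R,3S)-2,3-dimethyl-4-oxo-3,4-dihydro-2H-pyran-6-yl ring (other centres as in 28) | C=C(C)CC[C@H](C[C@@](CC=C(C)C)(C(O)=C1C(=O)OC(C)(C)OC1=O)C2=CC(=O)[C@@H](C)[C@@H](C)O2)C(=C)C | intermediate (not isolated)
31 | acylketene from 30: C8–C7(=O)–C6H=C5=O with ring B in place | C=C(C)CC[C@H](C[C@@](CC=C(C)C)(C(=O)C=C=O)C2=CC(=O)[C@@H](C)[C@@H](C)O2)C(=C)C | intermediate (not isolated)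
32 | (2R,3S,8R)-5-hydroxy-2,3-dimethyl-8-(3-methylbut-2-en-1-yl)-8-[(R)-5-methyl-2-(prop-1-en-2-yl)hex-5-en-1-yl]-2,3-dihydro-4H-chromene-4,7(8H)-dione (C6-unsubstituted core) | C=C(C)CC[C@H](C[C@@]1(CC=C(C)C)C(=O)C=C(O)C2=C1O[C@H](C)[C@H](C)C2=O)C(=C)C | intermediate
33 | (E)-hex-2-enal | CCC/C=C/C=O | starting material
34 | enol lactone: (4S)-4-propyl-3,4-dihydro-2H-pyran-2-one fused to ring A through O–C5=C6 of 32 (lactone oxygen on C5; an O7-linked isomer, if formed, should converge in step 19) | C=C(C)CC[C@H](C[C@@]1(CC=C(C)C)C(=O)C3=C(OC(=O)C[C@@H]3CCC)C2=C1O[C@H](C)[C@H](C)C2=O)C(=C)C | intermediate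
35 | (S)-3-[(2R,3S,8R)-5-hydroxy-2,3-dimethyl-8-(3-methylbut-2-en-1-yl)-8-[(R)-5-methyl-2-(prop-1-en-2-yl)hex-5-en-1-yl]-4,7-dioxo-3,4,7,8-tetrahydro-2H-chromen-6-yl]hexanoic acid | C=C(C)CC[C@H](C[C@@]1(CC=C(C)C)C(=O)C([C@@H](CCC)CC(=O)O)=C(O)C2=C1O[C@H](C)[C@H](C)C2=O)C(=C)C | target

**Count and risk**

Total steps: 19. Longest linear sequence: 15 (steps 1–4, 6–10, 14–19).

Steps most likely to fail:

1. Step 17. What may go wrong: the acylketene is consumed before C4a reaches C5, through release while ring B is still open, capture by residual methanol, ene or [2+2] reaction with the side-chain alkenes, or dimerisation. Fallback: the two events are decoupled through an isolable ketene precursor. Setting out from 28, brief heating with excess acetone in toluene at 90 °C should exchange the Meldrum's acid unit (loss of CO2) for the 2,2-dimethyl-1,3-dioxin-4-one F1, which tolerates chromatography. PPTS in MeOH and then CSA at 23 °C should remove the silyl group and close ring B by the same conjugate addition, giving the dihydropyranone dioxinone F2. F2 is purified and only then thermolysed (xylene, 140 °C, high dilution) to the same acylketene, and the route is rejoined at 32.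

2. Step 7. What may go wrong: poor discrimination of the two enolate faces, because the α-substituent is bulky and β-branched and its own stereocentre may oppose the catalyst. Fallback: substrate control in place of catalyst control. Setting out from 8 and commercial tert-butyl (S)-3-hydroxybutanoate (C[C@H](O)CC(=O)OC(C)(C)C), Fráter–Seebach alkylation of the dianion (LiN(i-Pr)2, THF–DMPU, −78 → −20 °C) with 8 should give the anti hydroxy ester F3. A second dianion alkylation with 13, from the same face opposite the carbinol methyl, should build the quaternary centre of hydroxy ester F4. Dess–Martin oxidation should give the methyl ketone F5. Its enol phosphate F6 (LiN(i-Pr)2, ClP(O)(OEt)2) is eliminated with more LiN(i-Pr)2 to the terminal alkyne, and the route is rejoined at 17.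

3. Step 18. What may go wrong: low facial selectivity at the β-carbon of an aliphatic acyl azolium, and acyl transfer to the enol oxygen without C–C bond formation. Fallback: a non-catalytic three-component annulation with separation of diastereomers. Setting out from 32, Knoevenagel condensation of butanal with 26 (L-proline cat., MeCN, 23 → 50 °C) should give 5-butylidene Meldrum's acid F7 in the flask. Michael addition of C6 and lactonisation with loss of acetone and CO2 should give 34 together with its epimer at the propyl-bearing carbon, the lactone F8. The two diastereomers are separated by chromatography and the route is rejoined at 34.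

Further compounds
F1 | step 17 | 6-substituted 2,2-dimethyl-4H-1,3-dioxin-4-one derived from 28 (silyloxy ynone retained) | C=C(C)CC[C@H](C[C@@](CC=C(C)C)(C1=CC(=O)OC(C)(C)O1)C#CC(=O)[C@@H](C)[C@@H](C)O[Si](CC)(CC)CC)C(=C)C
F2 | step 17 | dioxinone with ring B closed as the (2R,3S)-2,3-dimethyl-2,3-dihydropyran-4-one | C=C(C)CC[C@H](C[C@@](CC=C(C)C)(C1=CC(=O)OC(C)(C)O1)C2=CC(=O)[C@@H](C)[C@@H](C)O2)C(=C)C
F3 | step 7 | tert-butyl (2S,3S)-3-hydroxy-2-[(R)-5-methyl-2-(prop-1-en-2-yl)hex-5-en-1-yl]butanoate | C=C(C)CC[C@H](C[C@H](C(=O)OC(C)(C)C)[C@H](C)O)C(=C)C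
F4 | step 7 | tert-butyl (R)-2-[(S)-1-hydroxyethyl]-5-methyl-2-[(R)-5-methyl-2-(prop-1-en-2-yl)hex-5-en-1-yl]hex-4-enoate | C=C(C)CC[C@H](C[C@@](CC=C(C)C)(C(=O)OC(C)(C)C)[C@H](C)O)C(=C)C
F5 | step 7 | tert-butyl (R)-2-acetyl-5-methyl-2-[(R)-5-methyl-2-(prop-1-en-2-yl)hex-5-en-1-yl]hex-4-enoate | C=C(C)CC[C@H](C[C@@](CC=C(C)C)(C(=O)OC(C)(C)C)C(C)=O)C(=C)C
F6 | step 7 | diethyl enol phosphate of F5 | C=C(C)CC[C@H](C[C@@](CC=C(C)C)(C(=O)OC(C)(C)C)C(=C)OP(=O)(OCC)OCC)C(=C)C
F7 | step 18 | 5-butylidene-2,2-dimethyl-1,3-dioxane-4,6-dione | CCCC=C1C(=O)OC(C)(C)OC1=O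
F8 | step 18 | epimer of 34 at the propyl-bearing carbon (4R) | C=C(C)CC[C@H](C[C@@]1(CC=C(C)C)C(=O)C3=C(OC(=O)C[C@H]3CCC)C2=C1O[C@H](C)[C@H](C)C2=O)C(=C)C
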